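**Strategy.** In eremophilane numbering, ring A (C1, C2, C3, C4, C5, C10) is a [4+2] retron: the C1 oxygen marks a 2-alkoxydiene (C2=C1–C10=C5, with C10=C5 inside ring B) and C3–C4(CH3) a propene equivalent. A Diels–Alder reaction of an enantioenriched ring B diene with 2-nitropropene forms C2–C3 and C4–C5 in one operation, closes ring A and sets the quaternary C5 anti to a C9 silyloxy group installed by CBS reduction. Radical denitration then gives the C4 methyl. The axial C7 isopropenyl and C8 oxygen are introduced late, by trans-diaxial epoxide opening, after the trans ring fusion is fixed.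

Key step: step 6

Remark: bicyclic compounds carry eremophilane numbering (ring A: C1, C2, C3, C4, C5, C10; ring B: C5 to C10; C14 = CH3 on C5, C15 = CH3 on C4; "11,12,13-trinor" = no side chain on C7), and β is the face of C14. 2-Nitropropene is assumed to be made fresh (step 5) because it polymerises on storage.

Step 1
Reactants: 1 3-methylcyclohex-2-en-1-one
Product: 2 2-iodo-3-methylcyclohex-2-en-1-one
Conditions: I2, K2CO3, DMAP (cat.), THF/H2O, rt
Reagents that add atoms: iodine, II
Why: Amine-catalysed α-iodination of the enone (conjugate addition of DMAP, iodination of the enolate, elimination; Baylis–Hillman-type) should give the α-iodoenone, and no stereocentre is formed.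

Step 2
Reactants: 2 2-iodo-3-methylcyclohex-2-en-1-one
Product: 3 (S)-2-iodo-3-methylcyclohex-2-en-1-ol
Conditions: (R)-2-methyl-CBS-oxazaborolidine (10 mol %), BH3·SMe2, THF, −20 °C; MeOH quench
Reagents that add atoms: none
Why: Corey–Bakshi–Shibata reduction, with the iodovinyl carbon as the large group, should deliver hydride to one carbonyl face and set C9 as (S).

Step 3
Reactants: 3 (S)-2-iodo-3-methylcyclohex-2-en-1-ol
Product: 4 (S)-tert-butyl[(2-iodo-3-methylcyclohex-2-en-1-yl)oxy]dimethylsilane
Conditions: TBSCl, imidazole, DMF, rt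
Reagents that add atoms: tert-butyldimethylsilyl chloride, CC(C)(C)[Si](C)(C)Cl
Why: Standard silylation of the secondary allylic alcohol should give the bulky silyl ether that later shields one face of the diene; C9 is untouched.

Step 4
Reactants: 4 (S)-tert-butyl[(2-iodo-3-methylcyclohex-2-en-1-yl)oxy]dimethylsilane
Product: 5 (S)-tert-butyl{[2-(1-ethoxyvinyl)-3-methylcyclohex-2-en-1-yl]oxy}dimethylsilane
Conditions: Bu3SnC(OEt)=CH2, Pd(PPh3)4 (5 mol %), CuI (10 mol %), DMF, 60 °C; chromatography on Et3N-deactivated silica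
Reagents that add atoms: tributyl(1-ethoxyvinyl)stannane, CCCC[Sn](CCCC)(CCCC)C(=C)OCC
Why: Stille coupling of the vinyl iodide with the α-alkoxyvinylstannane should install the 2-ethoxydiene C2=C1(OEt)–C10=C5 without affecting C9.

Step 5
Reactants: 6 2-nitropropan-1-ol
Product: 8 2-nitropropene, via hydrogen phthalate 7 (not isolated)
Conditions: phthalic anhydride, 150–180 °C, 110 mmHg, distillation from the melt
Reagents that add atoms: none
Why: Esterification to the hydrogen phthalate and thermal β-elimination of the activated ester (E1cB-like) should give the nitroalkene, which distils as it forms; no stereocentre.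

Step 6
Reactants: 5 (S)-tert-butyl{[2-(1-ethoxyvinyl)-3-methylcyclohex-2-en-1-yl]oxy}dimethylsilane; 8 2-nitropropene
Product: 9 9β-(tert-butyldimethylsilyloxy)-1-ethoxy-4α-nitro-11,12,13-trinoreremophil-1(10)-ene (4β,5β-dimethyl; expected major C4 epimer)
Conditions: toluene, BHT (cat.), 60 °C, sealed tube
Reagents that add atoms: none
Why: The electron-rich 2-ethoxydiene and the electron-poor nitroalkene should combine in a normal-demand, strongly asynchronous Diels–Alder reaction in which C2–C3 forms ahead of C4–C5. The closest known reaction type is the [4+2] cycloaddition of 2-alkoxy- and 2-silyloxybutadienes with nitroalkenes, which gives enol ethers of 4-nitrocyclohexanones. Ring A is closed by intermolecular [4+2] cycloaddition, leaving the C1=C10 enol ether. C5 is set by approach of the nitroalkene anti to the C9 silyloxy group, which sits pseudoaxial to avoid A(1,2) strain with the ethoxyvinyl group, so C4 bonds on the α face and C14 ends β, cis to the C9 oxygen; the C4 configuration (nitro expected endo) is erased in step 7. The step needs regioselectivity (nitro-bearing carbon to C5) and facial selectivity; the first is secured by the matched polarisation of the diene (nucleophilic C2) and the nitroalkene (electrophilic CH2), the second by the silyl ether.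

Step 7
Reactants: 9 9β-(tert-butyldimethylsilyloxy)-1-ethoxy-4α-nitro-11,12,13-trinoreremophil-1(10)-ene
Product: 10 9β-(tert-butyldimethylsilyloxy)-1-ethoxy-11,12,13-trinoreremophil-1(10)-ene (4β,5β-dimethyl, 4αH)
Conditions: Bu3SnH, AIBN (cat.), toluene, 110 °C
Reagents that add atoms: none
Why: Radical denitration of the tertiary nitro group should give the C4 radical, which should abstract hydrogen from Bu3SnH on the α face, anti to the adjacent C14 methyl, setting C15 as 4β (cis to C14).

Step 8
Reactants: 10 9β-(tert-butyldimethylsilyloxy)-1-ethoxy-11,12,13-trinoreremophil-1(10)-ene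
Product: 12 9β-hydroxy-10αH-11,12,13-trinoreremophilan-1-one, via silyloxy ketone 11 (not isolated)
Conditions: 0.1 M HCl, THF, 0 °C → rt; then HF·pyridine, THF, 0 °C → rt
Reagents that add atoms: water, O
Why: Mild acid hydrolysis of the enol ether should protonate C10 on the α face, anti to C14 and to the pseudoaxial 9β-silyloxy group (kinetic control, trans ring fusion), and acidic desilylation should then free the 9β-hydroxyl without passing through an enolate that would eliminate it.

Step 9
Reactants: 12 9β-hydroxy-10αH-11,12,13-trinoreremophilan-1-one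
Product: 14 10αH-11,12,13-trinoreremophilane-1α,9β-diol, via alkoxyborohydride 13 (not isolated)
Conditions: Me4NBH(OAc)3, MeCN/AcOH, −20 °C
Reagents that add atoms: none
Why: In this Evans–Saksena directed reduction the axial 9β-alkoxyborohydride should deliver hydride intramolecularly to the β face of C1, giving the equatorial 1α-alcohol (1,3-anti diol) that external hydride, which attacks from the α face, would not give.

Step 10
Reactants: 14 10αH-11,12,13-trinoreremophilane-1α,9β-diol
Product: 15 1α-acetoxy-10αH-11,12,13-trinoreremophilan-9β-ol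
Conditions: Ac2O, pyridine, CH2Cl2, 0 °C
Reagents that add atoms: acetic anhydride, CC(=O)OC(C)=O
Why: Acetylation should occur only at the equatorial 1α-hydroxyl, because the axial 9β-hydroxyl is syn-axial to C14 and hindered like a steroidal 11β-alcohol.

Step 11
Reactants: 15 1α-acetoxy-10αH-11,12,13-trinoreremophilan-9β-ol
Product: 16 1α-acetoxy-10αH-11,12,13-trinoreremophilan-9-one
Conditions: Dess–Martin periodinane, NaHCO3, CH2Cl2, rt
Reagents that add atoms: none
Why: Dess–Martin oxidation under buffered, non-enolising conditions should give the C9 ketone without epimerising C10 or eliminating the C1 acetate.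

Step 12
Reactants: 16 1α-acetoxy-10αH-11,12,13-trinoreremophilan-9-one
Product: 19 1α-acetoxy-10αH-11,12,13-trinoreremophil-7-en-9-one, via lithium enolate 17 (not isolated), via sulfilimine 18 (not isolated)
Conditions: LiN(SiMe3)2, THF, −78 °C; then PhS(Cl)=NtBu, −78 °C
Reagents that add atoms: none
Why: Kinetic deprotonation by the hindered amide at the C8 methylene (not at the tertiary C10), sulfinimidoylation of the enolate and syn-elimination of the sulfilimine (selenoxide-type elimination) should give the C7=C8 enone in one flask.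

Step 13
Reactants: 19 1α-acetoxy-10αH-11,12,13-trinoreremophil-7-en-9-one
Product: 20 1α-acetoxy-10αH-11,12,13-trinoreremophil-7-en-9β-ol
Conditions: NaBH4, CeCl3·7H2O, MeOH, −78 °C
Reagents that add atoms: none
Why: Luche 1,2-reduction should add hydride from the α face, away from the syn-axial C14 methyl, giving the pseudoaxial 9β allylic alcohol.

Step 14
Reactants: 20 1α-acetoxy-10αH-11,12,13-trinoreremophil-7-en-9β-ol
Product: 21 1α-acetoxy-9α-(4-methoxyphenoxy)-10αH-11,12,13-trinoreremophil-7-ene
Conditions: 4-methoxyphenol, PPh3, DIAD, toluene, 0 °C → rt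
Reagents that add atoms: 4-methoxyphenol, COc1ccc(O)cc1
Why: Mitsunobu etherification displaces the axial oxyphosphonium group by SN2 and should invert C9 to the equatorial 9α aryl ether, which also serves as the C9 protecting group.

Step 15
Reactants: 21 1α-acetoxy-9α-(4-methoxyphenoxy)-10αH-11,12,13-trinoreremophil-7-ene
Product: 22 1α-acetoxy-7α,8α-epoxy-9α-(4-methoxyphenoxy)-10αH-11,12,13-trinoreremophilane
Conditions: mCPBA, NaHCO3, CH2Cl2, 0 °C
Reagents that add atoms: 3-chloroperoxybenzoic acid, OOC(=O)c1cccc(Cl)c1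
Why: Prilezhaev epoxidation should occur on the α face of the C7=C8 alkene, opposite the axial C14 methyl, as in 2-ene steroids with an angular methyl group.

Step 16
Reactants: 22 1α-acetoxy-7α,8α-epoxy-9α-(4-methoxyphenoxy)-10αH-11,12,13-trinoreremophilane
Product: 23 1α-acetoxy-9α-(4-methoxyphenoxy)-10αH-eremophil-11-en-8α-ol (7β-isopropenyl)
Conditions: CH2=C(CH3)MgBr (4 equiv), CuBr·SMe2 (2 equiv), THF, −78 → −40 °C; then 22, BF3·OEt2, −78 → −30 °C; aq. NH4Cl
Reagents that add atoms: isopropenylmagnesium bromide, C=C(C)[Mg]Br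
Why: Trans-diaxial epoxide opening (Fürst–Plattner rule) by the alkenyl cuprate should occur at C7 from the β face with inversion, setting 7β-isopropenyl and 8α-OH together, since attack at C8 would need a twist-boat and is further disfavoured by the adjacent C9 oxygen.

Step 17
Reactants: 23 1α-acetoxy-9α-(4-methoxyphenoxy)-10αH-eremophil-11-en-8α-ol
Product: 25 1α-acetoxy-8α-angeloyloxy-9α-(4-methoxyphenoxy)-10αH-eremophil-11-ene, via lithium alkoxide 24 (not isolated)
Conditions: LiN(SiMe3)2, THF, −78 °C; then angelic anhydride, −78 → 0 °C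
Reagents that add atoms: angelic anhydride, O=C(OC(=O)/C(C)=C\C)/C(C)=C\C
Why: Acylation of the preformed lithium alkoxide with the anhydride avoids nucleophilic catalysts that isomerise angelate to tiglate, so the (Z)-ester should be retained and no stereocentre is touched.

Step 18
Reactants: 25 1α-acetoxy-8α-angeloyloxy-9α-(4-methoxyphenoxy)-10αH-eremophil-11-ene
Product: 26 1α-acetoxy-8α-angeloyloxy-10αH-eremophil-11-en-9α-ol
Conditions: (NH4)2Ce(NO3)6, MeCN/H2O (4:1), 0 °C
Reagents that add atoms: none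
Why: Oxidative dearylation of the 4-methoxyphenyl ether should release the 9α-alcohol with its C–O bond intact, leaving the two esters and the isopropenyl group untouched.

Step 19
Reactants: 26 1α-acetoxy-8α-angeloyloxy-10αH-eremophil-11-en-9α-ol
Product: 27 1α-acetoxy-8α-angeloyloxy-10αH-eremophil-11-en-9-one (target)
Conditions: Dess–Martin periodinane, NaHCO3, CH2Cl2, 0 °C → rt
Reagents that add atoms: none
Why: Buffered Dess–Martin oxidation should give the C9 ketone without base, so the trans ring fusion at C10 (expected to be the less stable epimer once the C7 group is axial) and the β-acetoxy ketone should survive.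

**Compound list**

1 | 3-methylcyclohex-2-en-1-one | CC1=CC(=O)CCC1 | starting material
2 | 2-iodo-3-methylcyclohex-2-en-1-one | CC1=C(I)C(=O)CCC1 | intermediate
3 | (S)-2-iodo-3-methylcyclohex-2-en-1-ol | O[C@H]1CCCC(C)=C1I | intermediate
4 | (S)-tert-butyl[(2-iodo-3-methylcyclohex-2-en-1-yl)oxy]dimethylsilane | CC(C)(C)[Si](C)(C)O[C@H]1CCCC(C)=C1I | intermediate
5 | (S)-tert-butyl{[2-(1-ethoxyvinyl)-3-methylcyclohex-2-en-1-yl]oxy}dimethylsilane | CC(C)(C)[Si](C)(C)O[C@H]1CCCC(C)=C1C(=C)OCC | intermediate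
6 | 2-nitropropan-1-ol | CC(CO)[N+](=O)[O-] | starting material
7 | 2-nitropropyl hydrogen phthalate | CC(COC(=O)c1ccccc1C(=O)O)[N+](=O)[O-] | intermediate (not isolated)
8 | 2-nitropropene | C=C(C)[N+](=O)[O-] | intermediate
9 | 9β-(tert-butyldimethylsilyloxy)-1-ethoxy-4α-nitro-11,12,13-trinoreremophil-1(10)-ene | CCOC1=C2[C@@H](O[Si](C)(C)C(C)(C)C)CCC[C@]2(C)[C@](C)([N+](=O)[O-])CC1 | intermediate
10 | 9β-(tert-butyldimethylsilyloxy)-1-ethoxy-11,12,13-trinoreremophil-1(10)-ene | CCOC1=C2[C@@H](O[Si](C)(C)C(C)(C)C)CCC[C@]2(C)[C@@H](C)CC1 | intermediate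
11 | 9β-(tert-butyldimethylsilyloxy)-10αH-11,12,13-trinoreremophilan-1-one | O=C1CC[C@H](C)[C@@]2(C)CCC[C@H](O[Si](C)(C)C(C)(C)C)[C@H]12 | intermediate (not isolated)
12 | 9β-hydroxy-10αH-11,12,13-trinoreremophilan-1-one | O=C1CC[C@H](C)[C@@]2(C)CCC[C@H](O)[C@H]12 | intermediate
13 | tetramethylammonium diacetoxy(1-oxo-10αH-11,12,13-trinoreremophilan-9β-yloxy)hydroborate | C[N+](C)(C)C.O=C1CC[C@H](C)[C@@]2(C)CCC[C@H](O[BH-](OC(C)=O)OC(C)=O)[C@H]12 | intermediate (not isolated)
14 | 10αH-11,12,13-trinoreremophilane-1α,9β-diol | O[C@H]1CC[C@H](C)[C@@]2(C)CCC[C@H](O)[C@H]12 | intermediate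
15 | 1α-acetoxy-10αH-11,12,13-trinoreremophilan-9β-ol | CC(=O)O[C@H]1CC[C@H](C)[C@@]2(C)CCC[C@H](O)[C@H]12 | intermediate
16 | 1α-acetoxy-10αH-11,12,13-trinoreremophilan-9-one | CC(=O)O[C@H]1CC[C@H](C)[C@@]2(C)CCCC(=O)[C@H]12 | intermediate
17 | lithium 1α-acetoxy-10αH-11,12,13-trinoreremophil-8-en-9-olate | CC(=O)O[C@H]1CC[C@H](C)[C@@]2(C)CCC=C(O[Li])[C@H]12 | intermediate (not isolated)
18 | 1α-acetoxy-8-(N-tert-butyl-S-phenylsulfilimino)-10αH-11,12,13-trinoreremophilan-9-one | CC(=O)O[C@H]1CC[C@H](C)[C@@]2(C)CCC(S(=NC(C)(C)C)c3ccccc3)C(=O)[C@H]12 | intermediate (not isolated)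
19 | 1α-acetoxy-10αH-11,12,13-trinoreremophil-7-en-9-one | CC(=O)O[C@H]1CC[C@H](C)[C@@]2(C)CC=CC(=O)[C@H]12 | intermediate
20 | 1α-acetoxy-10αH-11,12,13-trinoreremophil-7-en-9β-ol | CC(=O)O[C@H]1CC[C@H](C)[C@@]2(C)CC=C[C@H](O)[C@H]12 | intermediate
21 | 1α-acetoxy-9α-(4-methoxyphenoxy)-10αH-11,12,13-trinoreremophil-7-ene | CC(=O)O[C@H]1CC[C@H](C)[C@@]2(C)CC=C[C@@H](Oc3ccc(OC)cc3)[C@H]12 | intermediate
22 | 1α-acetoxy-7α,8α-epoxy-9α-(4-methoxyphenoxy)-10αH-11,12,13-trinoreremophilane | CC(=O)O[C@H]1CC[C@H](C)[C@@]2(C)C[C@H]3O[C@H]3[C@@H](Oc4ccc(OC)cc4)[C@H]12 | intermediate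
23 | 1α-acetoxy-9α-(4-methoxyphenoxy)-10αH-eremophil-11-en-8α-ol | CC(=O)O[C@H]1CC[C@H](C)[C@@]2(C)C[C@H](C(C)=C)[C@@H](O)[C@@H](Oc3ccc(OC)cc3)[C@H]12 | intermediate
24 | lithium 1α-acetoxy-9α-(4-methoxyphenoxy)-10αH-eremophil-11-en-8α-olate | CC(=O)O[C@H]1CC[C@H](C)[C@@]2(C)C[C@H](C(C)=C)[C@@H](O[Li])[C@@H](Oc3ccc(OC)cc3)[C@H]12 | intermediate (not isolated)
25 | 1α-acetoxy-8α-angeloyloxy-9α-(4-methoxyphenoxy)-10αH-eremophil-11-ene | CC(=O)O[C@H]1CC[C@H](C)[C@@]2(C)C[C@H](C(C)=C)[C@@H](OC(=O)/C(C)=C\C)[C@@H](Oc3ccc(OC)cc3)[C@H]12 | intermediate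
26 | 1α-acetoxy-8α-angeloyloxy-10αH-eremophil-11-en-9α-ol | CC(=O)O[C@H]1CC[C@H](C)[C@@]2(C)C[C@H](C(C)=C)[C@@H](OC(=O)/C(C)=C\C)[C@@H](O)[C@H]12 | intermediate
27 | 1α-acetoxy-8α-angeloyloxy-10αH-eremophil-11-en-9-one (CNP0138236.2) | C=C(C)[C@H]1C[C@@]2(C)[C@H](C(=O)[C@@H]1OC(=O)/C(C)=C\C)[C@@H](OC(C)=O)CC[C@@H]2C | target

**Step count.** Total: 19 steps. Longest linear sequence: 18 steps (steps 1–4 and 6–19); step 5 is a one-step side branch.

**Steps most likely to fail, with fallbacks**

Step 6. Ring closure may stall at the congested C4–C5 bond, which joins two fully substituted carbons, and the nitroalkene may polymerise before it is consumed. The fallback sets out from 5 and comes back at 10. Diene 5 would be heated with methyl acrylate (toluene, 120 °C) in the same [4+2] sense, so that the new C4 centre is tertiary. Equilibration at C4 (NaOMe, MeOH) should favour the equatorial ester, giving 9β-(tert-butyldimethylsilyloxy)-1-ethoxy-4β-methoxycarbonyl-15-nor-11,12,13-trinoreremophil-1(10)-ene F1. Reduction with LiAlH4 would give the primary alcohol 9β-(tert-butyldimethylsilyloxy)-1-ethoxy-11,12,13-trinoreremophil-1(10)-en-15-ol F2. Tosylation (TsCl, pyridine) would give the 15-tosylate F3, and displacement with LiEt3BH would give the C15 methyl compound 10.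

Step 8. During enol ether hydrolysis the allylic C9 oxygen may be lost by acid-promoted ionisation or β-elimination, and C10 may epimerise to the cis ring fusion. The fallback sets out from 4 and comes back at 14; it avoids a C1 carbonyl altogether. Stille coupling of 4 with tributyl(vinyl)stannane (Pd(PPh3)4, CuI) would give (S)-tert-butyl[(3-methyl-2-vinylcyclohex-2-en-1-yl)oxy]dimethylsilane F4. Cycloaddition of F4 with 8 (toluene, 80 °C or high pressure), again forming C2–C3 and C4–C5, would give 9β-(tert-butyldimethylsilyloxy)-4α-nitro-11,12,13-trinoreremophil-1(10)-ene F5. Bu3SnH/AIBN would give the denitrated alkene 9β-(tert-butyldimethylsilyloxy)-11,12,13-trinoreremophil-1(10)-ene F6. Hydroboration–oxidation (BH3·THF; NaOH, H2O2) adds H to C10 and OH to C1 syn on the α face, anti to C14 and the silyloxy group, and should give 9β-(tert-butyldimethylsilyloxy)-10αH-11,12,13-trinoreremophilan-1α-ol F7. Desilylation with Bu4NF would give diol 14.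

Step 16. Attack at C7 is syn-axial to C14 and may be slow, so that the organometallic attacks the C1 acetate or the epoxide rearranges under BF3 activation. The fallback sets out from 21 and comes back at 23; it uses a more electrophilic cyclic sulfate. Dihydroxylation of 21 on the α face (OsO4 cat., N-methylmorpholine N-oxide) would give 1α-acetoxy-9α-(4-methoxyphenoxy)-10αH-11,12,13-trinoreremophilane-7α,8α-diol F8. SO2Cl2/Et3N (CH2Cl2, −78 °C) would give the 7α,8α-cyclic sulfate F9. The same cuprate at −78 °C should open F9 trans-diaxially at C7, and hydrolysis of the resulting C8 sulfate monoester (cat. H2SO4, H2O, THF) would give 23.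

**Further compounds**

F1 | step 6 | 9β-(tert-butyldimethylsilyloxy)-1-ethoxy-4β-methoxycarbonyl-15-nor-11,12,13-trinoreremophil-1(10)-ene | CCOC1=C2[C@@H](O[Si](C)(C)C(C)(C)C)CCC[C@]2(C)[C@@H](C(=O)OC)CC1
F2 | step 6 | 9β-(tert-butyldimethylsilyloxy)-1-ethoxy-11,12,13-trinoreremophil-1(10)-en-15-ol | CCOC1=C2[C@@H](O[Si](C)(C)C(C)(C)C)CCC[C@]2(C)[C@@H](CO)CC1
F3 | step 6 | 9β-(tert-butyldimethylsilyloxy)-1-ethoxy-11,12,13-trinoreremophil-1(10)-en-15-yl 4-methylbenzenesulfonate | CCOC1=C2[C@@H](O[Si](C)(C)C(C)(C)C)CCC[C@]2(C)[C@@H](COS(=O)(=O)c3ccc(C)cc3)CC1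
F4 | step 8 | (S)-tert-butyl[(3-methyl-2-vinylcyclohex-2-en-1-yl)oxy]dimethylsilane | CC(C)(C)[Si](C)(C)O[C@H]1CCCC(C)=C1C=C
F5 | step 8 | 9β-(tert-butyldimethylsilyloxy)-4α-nitro-11,12,13-trinoreremophil-1(10)-ene | C1=C2[C@@H](O[Si](C)(C)C(C)(C)C)CCC[C@]2(C)[C@](C)([N+](=O)[O-])CC1
F6 | step 8 | 9β-(tert-butyldimethylsilyloxy)-11,12,13-trinoreremophil-1(10)-ene | C1=C2[C@@H](O[Si](C)(C)C(C)(C)C)CCC[C@]2(C)[C@@H](C)CC1
F7 | step 8 | 9β-(tert-butyldimethylsilyloxy)-10αH-11,12,13-trinoreremophilan-1α-ol | O[C@H]1CC[C@H](C)[C@@]2(C)CCC[C@H](O[Si](C)(C)C(C)(C)C)[C@H]12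
F8 | step 16 | 1α-acetoxy-9α-(4-methoxyphenoxy)-10αH-11,12,13-trinoreremophilane-7α,8α-diol | CC(=O)O[C@H]1CC[C@H](C)[C@@]2(C)C[C@@H](O)[C@@H](O)[C@@H](Oc3ccc(OC)cc3)[C@H]12
F9 | step 16 | 1α-acetoxy-9α-(4-methoxyphenoxy)-10αH-11,12,13-trinoreremophilane-7α,8α-diyl cyclic sulfate | CC(=O)O[C@H]1CC[C@H](C)[C@@]2(C)C[C@H]3OS(=O)(=O)O[C@H]3[C@@H](Oc4ccc(OC)cc4)[C@H]12
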